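Two constants can be read from the oak run, and at a planned charge each turns into a share or a time, so you can choose the next flask from them.

| flask | substrate | temperature | remark | time |
|---|---|---|---|---|
| elm | 1.4 M | −10 °C | run made earlier |  |
| oak | 2.2 M | 25 °C | run made earlier |  |
| noon | 1.0 M | 25 °C |  | 5.0 min |
| dawn | 1.0 M | −5 °C |  | 5.0 min |
| autumn | 1.0 M | 55 °C |  | 5.0 min |

| run | time / min | target / % | substrate / % |
|---|---|---|---|
| elm | 2.00 | 10.9 | 76.4 |
| elm | 6.00 | 27.4 | 45.9 |
| elm | 12.0 | 40.2 | 27.7 |
| elm | 15.0 | 47.6 | 20.6 |
| elm | 25.0 | 55.2 | 11.7 |
| oak | 0.333 | 52.9 | 28.4 |
| oak | 0.667 | 49.0 | 26.1 |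
| oak | 1.00 | 45.4 | 22.9 |
| oak | 2.00 | 41.1 | 18.7 |
| oak | 4.00 | 35.6 | 13.0 |

(each reading ± 1 percentage point)



- which flask leads in amount of target, in percent of the substrate charged ("all alike" within 1.5 percentage points) (noon / dawn / autumn / all alike)
- how much target is there at the end, in percent of the substrate charged: noon
- how much target is there at the end, in percent of the substrate charged: dawn
- how much target is there at the end, in percent of the substrate charged: autumn

Look first at target against substrate in oak: their ratio climbs from 1.86 to 2.74 as the flask drains, so a fixed ratio won't describe it. But square the target concentration and divide by the substrate concentration, and the first reading gives 2.17 M and the last 2.14 M. Their mean is 2.16 M; call it Q, the end-point quotient, the equilibrium constant as read at this temperature. It behaves as if each target came out with an equal partner, and it means that at one temperature a thinner flask holds more of its pool as target.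

The pool, substrate plus target, falls too. Divide oak's loss by the elapsed time and by the first and last substrate concentrations, and you have a drain constant; taken at a charge of 1.0 M, call it D, and it reads 1.10 min⁻¹.

Now charge noon. Q puts target near 0.744 M and substrate near 0.256 M. The drain time τ, one over D times the square of charge over substrate, is 13.9 min, longer than the 5.0 min allowed. Let the drain slow as the pool shrinks, so the pool becomes the charge over one plus time over τ: 0.735 M. Q then gives me 0.579 M, or 57.9% of the charge. Elm still had 45.9% substrate at 6.00 min, so I expect dawn unfinished. The same drain constant in the colder elm, taken at the same charge, is 0.0709 min⁻¹, smaller than oak's, so I expect autumn to drain fast. I would run noon.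

The forecast also names noon, with 45%, 37% for dawn and 5% for autumn; of noon it says “the pool falls to about 64%, so target is about 45%”. My noon figure stands above its figure.

The flasks give 56.7% at noon, 42.5% at dawn and 6.38% at autumn, so noon leads.

    substrate ⇌ target + by-product (K = 2.00 M, k = 0.110 s⁻¹, Ea = 86.0 kJ mol⁻¹, ΔH = −78.0 kJ mol⁻¹)
    2 substrate → self-condensation product (k = 0.00930 M⁻¹ s⁻¹, Ea = 55.0 kJ mol⁻¹)
    (constants at 25 °C)

At noon, substrate and target with by-product relax with a half-life of 0.0670 min, short against the 5.0 min, while the whole flask moves with a half-life of 5.55 min. At the end of noon, target squared over substrate stands at 2.03 M, against the 2.16 M read in oak. In a neighbour flask, noon thinned to 0.25 M, Q gives target at 90.5% of the charge before any drain; computed, that neighbour flask holds 87.2%.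

The numbers in the tables come from a simulation on assumed constants, and the scatter is random.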